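## The problem

- The target is a eudesmane. Rings A and B share the C5–C10 bond, C5 lies in the tetrasubstituted C4=C5 alkene and C10 is a quaternary, methyl-bearing carbon. The ring fusion therefore has no hydrogen that could be corrected later and must be right when the C–C bond is made.
- The four stereocentres (3S, 7R, 8R, 10R) all carry their substituent on the face of the C10 methyl. In the ring B chair this means an axial methyl, an equatorial C7 branch and an axial O8 that is 1,3-diaxial to the methyl.
- C7 is the one centre a chiral-pool terpene can supply, and through the chair preference of ring B it can set C10. The C10 methyl then biases hydride delivery to C3 and blocks axial delivery to C8, so both carbinols can come from ketones. C8 must be set kinetically, because equilibration would favour the equatorial epimer.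
- Several groups are fragile. The 2-substituted acrylate is open to conjugate addition, reduction and polymerisation. The (E)-3-methylpent-2-enoate loses geometry or deconjugates after γ-deprotonation. C7–H becomes α to a carbonyl and allylic once C8 is a ketone, which invites epimerisation or drift of the exocyclic alkene into conjugation.
- Two different esters on secondary oxygens must be told apart, so these groups have to arrive late and in a fixed order.
- The enabling feature is the substitution of ring B: the C10 methyl and, para to it, the three-carbon branch on C7. This is the arrangement of carvone if the enone carbonyl is placed at C9, its α-carbon at C10 and its β-carbon at C5.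
- A ketone-bearing chain on C5 then has its C4 hydrogen α to one carbonyl and γ to the other. The extended enolate is nucleophilic at C10, so ring A can close through a C1–C10 bond while the alkene moves to C4=C5.
- The price is that the ring B oxygen is at C9 and has to be moved to C8.

## Retrosynthesis

**O3–acyl bond (22 ⇒ 20 + 21).** The enoate is the most base-sensitive group and is cut first. The precursor 20 has a single free hydroxyl, so no selectivity is needed. The forward reaction must acylate a hindered allylic alcohol without a strong base, so that the E geometry of acid 21 survives.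

**C12 oxidation level and silyl groups (20 ⇒ 19 ⇒ 18 ⇒ 17 ⇒ 16).** The acrylate would not survive the hydride and organolithium steps, so it is traced back through acid 19 and enal 18 to the primary allylic alcohol 17, and 17 to its bis-silyl ether 16. Unmasking both hydroxyls together saves a step over orthogonal protection. The forward oxidation must take the primary allylic alcohol and leave the hindered secondary one at C3.

**C8–O and C8–H (16 ⇒ 15 ⇒ 14).** The acetate comes from the axial alcohol 15, and that from ketone 14 by cutting the C8–H bond. Oxygenating a C9 enolate directly would attack anti to the C10 methyl and give the wrong, equatorial epimer. A ketone with a bulky hydride gives the axial alcohol, because the syn-axial methyl closes the axial approach.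

**1,2-Carbonyl transposition (14 ⇒ 13 ⇒ 11 ⇒ 10).** The C8 ketone is derived from the C9 ketone 10 through vinyl sulfide 13 and tosylhydrazone 11. C10 is quaternary, so 10 can be functionalised only at C8 and no regiochemical question arises. The sulfenylation–Shapiro form is preferred over the reduction–elimination form because it needs no anti-periplanar arrangement at the neopentyl C9.

**C3–H and C12–O (10 ⇒ 9 ⇒ 8 ⇒ 7).** Silyl ether 10 comes from diol 9, 9 from hydroxy dione 8 by 1,2-reduction of the enone, and 8 from dione 7 by allylic oxidation. The C12 oxygen is introduced at the stage of 7 because there C4=C5 is part of an enone and the isopropenyl group is the only electron-rich alkene. After reduction at C3 the tetrasubstituted alkene would compete for SeO2. The reduction must distinguish the enone from the saturated C9 ketone.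

**C1–C10, the key cut (7 ⇒ 6).** Cutting C1–C10 opens ring A to a monocyclic enone 6 with a vinyl ketone chain on C5. The neighbouring cut C4–C5 with C5–C10 kept (a Robinson-type aldol closure) would need the quaternary centre to be made first on a ring without the C9 activating group. The chosen cut forms the quaternary centre and the ring in one isomerisation and removes one ring and one stereocentre. The forward reaction needs deprotonation at C4, attack through C10 and a facial preference set by C7.

**Chain assembly and origin of ring B (6 ⇒ 5 ⇒ 3 ⇒ 1 + 2 + 4).** Enone 6 is a 3-substituted 2-methylcyclohexenone. It comes from tertiary allylic alcohol 5 by oxidative 1,3-transposition, 5 from Weinreb amide 3 and vinyl Grignard reagent 4 (C2–C3 bond), and 3 from (R)-carvone 1 and propanamide 2 (C4–C5 bond). The transposition moves the carbonyl from carvone C1 to C3 and so reverses the sense in which the ring is read. For that reason (R)-carvone, and not its enantiomer, supplies the C7 configuration of 22.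

## Roads not taken

**Alternative 1:** Both rings are opened at once by cutting C5–C10 and C3–C4. This leads to an acyclic keto ester in which a but-2-ynyl unit (the future C15–C4–C5–C6) and a 1-silyloxy diene (C3 to C10) are tied through C6–C9. Forward, Ni(cod)2 (zerovalent nickel) with a triaryl phosphite would add the unactivated alkyne across the diene and give A1, a 3-silyloxy-eudesma-1,4-dien-8-one with a tert-butyl acetate chain on C7.
- Merits: two rings and the quaternary centre form in one catalytic step; the C8 ketone is in place; C3–O and the C10 methyl are fixed relative to each other by suprafacial addition.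
- Weak points: C10 arises from a fully substituted diene terminus; both diene geometries must be pure because they encode the C3/C10 relationship; the facial choice rests on one epimerisable tether centre (C7, α to the ketone) that needs its own asymmetric synthesis.
- After cyclisation the C1=C2 alkene must be reduced beside C4=C5 and the acetate chain still needs α-methylenation.
- Comparison: this road is better in ring-forming economy and needs no C9-to-C8 oxygen shift (steps 8–10 here). The chosen plan offers an enantiopure ring B with the branch already attached and closely precedented reaction types throughout.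

**Alternative 2:** Ring B is cut at C9–C10 and C5–C6, a Diels–Alder disconnection to a methoxy methyl benzoquinone (ring A) and a 2-silyloxybutadiene bearing the acetate chain. A chiral oxazaborolidinium triflimide would direct the diene to the methyl-bearing quinone alkene and give cis-fused A2, with C10 set absolutely and the C8 oxygen present as a silyl enol ether.
- Merits: catalytic enantiocontrol of the quaternary centre in the bond-forming event; two simple achiral partners; either enantiomer available; oxygen at C3 and C8 from the start.
- Weak points: ring A arrives as an enedione, so the C1 carbonyl must be deleted, C4 needs methyl addition and dehydration to give C4=C5, and the vinylogous ester must become the 3β-carbinol.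
- C7 is not set by the cycloaddition and the orientation of the diene on the unsymmetrical quinone needs catalyst control.
- Comparison: this road is superior in convergence and in independence from a natural starting material. The chosen plan has far fewer redox corrections in ring A and has C7 secured before any ring is made.

**Alternative 3:** Only C4=C5 is cut. Ring A opens to a ring B cyclohexane with an exocyclic methylene at C5 and, on a C10 centre set earlier by a catalytic enantioselective alkylation, a chain ending in the C3 silyloxy carbinol and an isopropenyl group. Ring-closing metathesis with an N-o-tolyl second-generation Hoveyda–Grubbs-type complex, RuCl2(=CH-C6H4-2-O-i-Pr)(1,3-di-o-tolylimidazolidin-2-ylidene), would give A3 with loss of ethene.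
- Merits: the C8 oxygen is in place as a ketal, C3 is set before ring closure, and the closure is neutral and functional-group tolerant.
- Weak points: a tetrasubstituted alkene from two 1,1-disubstituted alkenes beside a quaternary centre is the hardest class of metathesis.
- A3 has no substituent on C7, so the three-carbon branch and its configuration must be added later through the C8 ketone enolate, and C3 needs a separate stereoselective step.
- Comparison: this road needs no carbonyl transposition. The chosen plan sets C7 first and lets it direct C10, and carries the branch from the start.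

Key step: step 4

Remark: (2E)-3-methylpent-2-enoic acid 21 is taken as a purchasable, geometrically pure reagent. Eudesmane numbering is used for all bicyclic compounds (C12 is the oxidised carbon and C13 the methylene of the C7 branch). The descriptors at C7 and C10 change between 7–12 and 13–22 only because substituent priorities change; the spatial arrangement stays the same.

## Route

Step 1
Reactants: 1 (R)-(−)-carvone; 2 N-methoxy-N-methylpropanamide
Product: 3 2-[(5R)-1-hydroxy-2-methyl-5-(prop-1-en-2-yl)cyclohex-2-en-1-yl]-N-methoxy-N-methylpropanamide (diastereomer mixture at the carbinol carbon and the α-methyl carbon)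
Conditions: 2, LiN(i-Pr)2, THF, −78 °C; then 1, −78 °C; AcOH, −78 °C
Reagents that add atoms: none
Why: Kinetic aldol-type 1,2-addition of the lithium amide enolate to the enone carbonyl; the cold acidic quench prevents retro-aldol and equilibration to the conjugate adduct. The two new centres form as a mixture, which does not matter because both become sp2 in steps 3 and 4; the carvone centre is untouched.

Step 2
Reactants: 3 (β-hydroxy Weinreb amide); 4 vinylmagnesium bromide
Product: 5 4-[(5R)-1-hydroxy-2-methyl-5-(prop-1-en-2-yl)cyclohex-2-en-1-yl]pent-1-en-3-one (diastereomer mixture)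
Conditions: CH2=CHMgBr (3 equiv), THF, −20 → 0 °C; inverse quench into cold aq. KHSO4
Reagents that add atoms: none
Why: Weinreb ketone synthesis: one equivalent forms the magnesium alkoxide, the next adds to the amide to give a chelated tetrahedral intermediate that collapses only on work-up, so no over-addition occurs. The inverse acidic quench keeps the released N,O-dimethylhydroxylamine protonated so that it cannot add to the vinyl ketone.

Step 3
Reactants: 5 (tertiary allylic alcohol)
Product: 6 (5S)-2-methyl-3-(3-oxopent-4-en-2-yl)-5-(prop-1-en-2-yl)cyclohex-2-en-1-one (both C4 epimers; in eudesmane terms C9 ketone, C10 methyl, chain on C5, isopropenyl on C7)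
Conditions: [C5H5NH][CrO3Cl] (pyridinium chlorochromate), Celite, CH2Cl2, 25 °C
Reagents that add atoms: pyridinium chlorochromate, [O-][Cr](=O)(=O)Cl.c1cc[nH+]cc1
Why: Babler–Dauben oxidative transposition: the chromate ester of the tertiary allylic alcohol undergoes a [3,3] shift and the transposed secondary chromate is oxidised by hexavalent chromium. The oxygen moves from carvone C1 to C3 and the chain ends on the β-carbon of the new enone.

Step 4
Reactants: 6 (enone with vinyl ketone chain)
Product: 7 (7S,10S)-eudesma-4,11-diene-3,9-dione (C10 methyl cis to the C7 isopropenyl group)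
Conditions: KOt-Bu (0.2 equiv), t-BuOH–THF (1:1), 0.01 M, 0 → 25 °C
Reagents that add atoms: none
Why: KOt-Bu removes the C4 hydrogen, which is α to the C3 ketone and γ to the C9 enone, to give an anion delocalised from O3 to O9; its C10 terminus adds to C1 of the vinyl ketone and protonation at C2 leaves the C4=C5 enone, the quaternary C10 and an isolated C9 ketone (intramolecular vinylogous Michael addition, that is, deconjugative α-alkylation of an enone dienolate, which is the closest known reaction type). Ring A closes in a 6-(enolexo)-endo-trig mode; attack through C4 would give a four-membered ring and attack from C8 an eight-membered or bridgehead-alkene ring, so no other cyclisation competes, and deprotonation at C6 leads to the same product after conjugation. Both C4 epimers of 6 converge because C4 becomes sp2. C10 is the only new stereocentre and is controlled by C7: C1 must stay near the plane of the C4=C5 bond, so it becomes equatorial on ring B and the methyl axial, and the chair with an equatorial isopropenyl group then has the methyl cis to it, whereas the C10 epimer needs an axial isopropenyl group or a twisted ring B. Because C5 and C9 are sp2 this preference is smaller than a normal equatorial preference, so catalytic base in a protic medium is used to keep the addition reversible (retro-Michael through the C2 enolate) and let the cis isomer accumulate. High dilution secures ring closure over intermolecular addition to the vinyl ketone.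

Step 5
Reactants: 7 (dione)
Product: 8 (7S,10S)-12-hydroxyeudesma-4,11(13)-diene-3,9-dione
Conditions: SeO2 (0.5 equiv), t-BuOOH (decane solution), CH2Cl2, 25 °C
Reagents that add atoms: selenium dioxide, O=[Se]=O; tert-butyl hydroperoxide, CC(C)(C)OO
Why: Catalytic SeO2 allylic oxidation (ene reaction, then [2,3]-sigmatropic shift) with t-BuOOH as terminal oxidant. In 7 the isopropenyl group is the only electron-rich alkene, and a methyl hydrogen is abstracted in preference to the C7 methine, as with carvone itself. Any enal from over-oxidation is returned to the alcohol in step 6.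

Step 6
Reactants: 8 (hydroxy dione)
Product: 9 (3S,7S,10S)-3,12-dihydroxyeudesma-4,11(13)-dien-9-one (3β-alcohol, cis to the C10 methyl)
Conditions: NaBH4, CeCl3·7H2O, MeOH, −78 → −40 °C
Reagents that add atoms: none
Why: Luche reduction: CeCl3 in methanol directs NaBH4 to 1,2-reduction of the conjugated ketone ahead of the saturated, α-quaternary C9 ketone, the selectivity known for steroidal 4-ene-3,17-diones. Hydride enters axially on the face opposite the C10 methyl and gives the equatorial 3β-alcohol.

Step 7
Reactants: 9 (diol)
Product: 10 (3S,7S,10S)-3,12-bis(tert-butyldimethylsilyloxy)eudesma-4,11(13)-dien-9-one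
Conditions: TBSCl, imidazole, DMAP (cat.), DMF, 25 → 40 °C
Reagents that add atoms: tert-butyldimethylsilyl chloride, CC(C)(C)[Si](C)(C)Cl
Why: Standard silylation of the primary and the secondary allylic hydroxyl in one operation; the ketone is untouched and both ethers tolerate the organolithium, mercury and hydride steps that follow.

Step 8
Reactants: 10 (C9 ketone)
Product: 11 (E)-p-toluenesulfonylhydrazone of 10 at C9, (3S,7S,10S)
Conditions: TsNHNH2, MgSO4, EtOH, 60 °C
Reagents that add atoms: p-toluenesulfonohydrazide, Cc1ccc(cc1)S(=O)(=O)NN
Why: Condensation at the only carbonyl group under neutral conditions that spare the silyl ethers. The sulfonamide nitrogen settles syn to C8, away from the quaternary C10, as the syn-directed deprotonation of step 9 requires.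

Step 9
Reactants: 11 (tosylhydrazone)
Product: 13 (3S,7R,10R)-3,12-bis(tert-butyldimethylsilyloxy)-8-(methylsulfanyl)eudesma-4,8,11(13)-triene, via 8-methylsulfanyl tosylhydrazone 12 (not isolated)
Conditions: n-BuLi (2.1 equiv), TMEDA, THF, −78 → −30 °C; MeSSMe, −78 °C; n-BuLi (1.2 equiv), −78 → 20 °C; H2O
Reagents that add atoms: dimethyl disulfide, CSSC
Why: The hydrazone dianion can form only at C8 and is sulfenylated by MeSSMe; further base removes the remaining C8 hydrogen and Shapiro fragmentation (loss of sulfinate and N2) gives the C9 vinyllithium, which is protonated to the C8 vinyl sulfide. This is the sulfenylation–Shapiro form of the 1,2-carbonyl transposition. Near-stoichiometric base limits metalation at the doubly allylic C7–H.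

Step 10
Reactants: 13 (vinyl sulfide)
Product: 14 (3S,7R,10R)-3,12-bis(tert-butyldimethylsilyloxy)eudesma-4,11(13)-dien-8-one
Conditions: HgCl2, CaCO3, MeCN–H2O (4:1), 50 °C
Reagents that add atoms: water, O
Why: Hydrolysis of the vinyl sulfide assisted by divalent mercury: protonation at C9, addition of water to the thionium ion at C8, and loss of the thiolate to mercury. C7 is not part of the enol ether, and the carbonate buffer keeps the β,γ-unsaturated ketone from epimerising at C7 or drawing the exocyclic alkene into conjugation.

Step 11
Reactants: 14 (C8 ketone)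
Product: 15 (3S,7R,8R,10R)-3,12-bis(tert-butyldimethylsilyloxy)eudesma-4,11(13)-dien-8-ol (axial 8β-alcohol, cis to the C7 branch and the C10 methyl)
Conditions: LiBH(s-Bu)3, THF, −78 °C; then H2O
Reagents that add atoms: none
Why: The bulky hydride cannot approach C8 axially past the syn-axial C10 methyl and attacks equatorially, giving the axial alcohol cis to the C7 branch, the outcome known for the reduction of isopulegone to neoisopulegol. The low temperature prevents enolisation toward C7.

Step 12
Reactants: 15 (C8 alcohol)
Product: 16 (3S,7R,8R,10R)-8-acetoxy-3,12-bis(tert-butyldimethylsilyloxy)eudesma-4,11(13)-diene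
Conditions: Ac2O, Et3N, DMAP, CH2Cl2, 25 °C
Reagents that add atoms: acetic anhydride, CC(=O)OC(C)=O
Why: DMAP-catalysed acetylation of the single free hydroxyl; the nucleophilic catalyst overcomes the hindrance of the axial position.

Step 13
Reactants: 16 (bis-silyl ether acetate)
Product: 17 (3S,7R,8R,10R)-8-acetoxyeudesma-4,11(13)-diene-3,12-diol
Conditions: HF·pyridine, pyridine, THF, 0 → 25 °C
Reagents that add atoms: none
Why: Fluoride-driven cleavage of both silyl ethers in a buffered, weakly acidic medium; no alkoxide is formed, which avoids acetate migration from O8 to the new primary hydroxyl.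

Step 14
Reactants: 17 (diol)
Product: 18 (3S,7R,8R,10R)-8-acetoxy-3-hydroxyeudesma-4,11(13)-dien-12-al
Conditions: TEMPO (cat.), PhI(OAc)2, CH2Cl2, 25 °C
Reagents that add atoms: none
Why: Oxoammonium (TEMPO) oxidation with PhI(OAc)2 as terminal oxidant is selective for the primary allylic alcohol over the hindered secondary allylic alcohol at C3 and stops at the aldehyde.

Step 15
Reactants: 18 (enal)
Product: 19 (3S,7R,8R,10R)-8-acetoxy-3-hydroxyeudesma-4,11(13)-dien-12-oic acid
Conditions: NaClO2, NaH2PO4, 2-methylbut-2-ene, t-BuOH–H2O, 0 → 25 °C
Reagents that add atoms: sodium chlorite, [Na+].[O-]Cl=O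
Why: Pinnick oxidation turns the enal into the acrylic acid without touching the alkenes or the free alcohol; the scavenger alkene removes hypochlorous acid before it can add to C4=C5.

Step 16
Reactants: 19 (acid)
Product: 20 methyl (3S,7R,8R,10R)-8-acetoxy-3-hydroxyeudesma-4,11(13)-dien-12-oate
Conditions: Me3SiCHN2, MeOH–toluene (1:4), 0 °C
Reagents that add atoms: (trimethylsilyl)diazomethane, C[Si](C)(C)C=[N+]=[N-]
Why: O-Methylation of the carboxylic acid by the diazoalkane under neutral conditions; the alcohol, the acetate and the acrylate double bond are inert.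

Step 17
Reactants: 20 (hydroxy ester); 21 (2E)-3-methylpent-2-enoic acid
Product: 22 methyl (3S,7R,8R,10R)-8-acetoxy-3-[(2E)-3-methylpent-2-enoyloxy]eudesma-4,11(13)-dien-12-oate (target)
Conditions: 21, DCC, DMAP (cat.), CH2Cl2, 0 → 25 °C
Reagents that add atoms: none
Why: Steglich esterification of the only free hydroxyl. No strong base is present, so γ-deprotonation of the activated acid, which would scramble the E geometry or deconjugate the alkene, is avoided.

## Compound list

1 | (R)-(−)-carvone | CC1=CC[C@H](CC1=O)C(C)=C | starting material
2 | N-methoxy-N-methylpropanamide | CCC(=O)N(C)OC | starting material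
3 | 2-[(5R)-1-hydroxy-2-methyl-5-(prop-1-en-2-yl)cyclohex-2-en-1-yl]-N-methoxy-N-methylpropanamide (diastereomer mixture) | CC1=CC[C@H](CC1(O)C(C)C(=O)N(C)OC)C(C)=C | intermediate
4 | vinylmagnesium bromide | C=C[Mg]Br | starting material
5 | 4-[(5R)-1-hydroxy-2-methyl-5-(prop-1-en-2-yl)cyclohex-2-en-1-yl]pent-1-en-3-one (diastereomer mixture) | CC1=CC[C@H](CC1(O)C(C)C(=O)C=C)C(C)=C | intermediate
6 | (5S)-2-methyl-3-(3-oxopent-4-en-2-yl)-5-(prop-1-en-2-yl)cyclohex-2-en-1-one (C4 epimers) | C=CC(=O)C(C)C1=C(C)C(=O)C[C@H](C1)C(C)=C | intermediate
7 | (7S,10S)-eudesma-4,11-diene-3,9-dione | C=C(C)[C@H]1CC2=C(C)C(=O)CC[C@]2(C)C(=O)C1 | intermediate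
8 | (7S,10S)-12-hydroxyeudesma-4,11(13)-diene-3,9-dione | C=C(CO)[C@H]1CC2=C(C)C(=O)CC[C@]2(C)C(=O)C1 | intermediate
9 | (3S,7S,10S)-3,12-dihydroxyeudesma-4,11(13)-dien-9-one | C=C(CO)[C@H]1CC2=C(C)[C@@H](O)CC[C@]2(C)C(=O)C1 | intermediate
10 | (3S,7S,10S)-3,12-bis(tert-butyldimethylsilyloxy)eudesma-4,11(13)-dien-9-one | C=C(CO[Si](C)(C)C(C)(C)C)[C@H]1CC2=C(C)[C@@H](O[Si](C)(C)C(C)(C)C)CC[C@]2(C)C(=O)C1 | intermediate
11 | (E)-p-toluenesulfonylhydrazone of 10 at C9, (3S,7S,10S) | C=C(CO[Si](C)(C)C(C)(C)C)[C@H]1CC2=C(C)[C@@H](O[Si](C)(C)C(C)(C)C)CC[C@]2(C)/C(=N/NS(=O)(=O)c3ccc(C)cc3)C1 | intermediate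
12 | 8-(methylsulfanyl) derivative of 11, (3S,7R,10S), C8 epimers, formed as its lithium salt | C=C(CO[Si](C)(C)C(C)(C)C)[C@H]1CC2=C(C)[C@@H](O[Si](C)(C)C(C)(C)C)CC[C@]2(C)C(=NNS(=O)(=O)c3ccc(C)cc3)C1SC | intermediate (not isolated)
13 | (3S,7R,10R)-3,12-bis(tert-butyldimethylsilyloxy)-8-(methylsulfanyl)eudesma-4,8,11(13)-triene | C=C(CO[Si](C)(C)C(C)(C)C)[C@H]1CC2=C(C)[C@@H](O[Si](C)(C)C(C)(C)C)CC[C@]2(C)C=C1SC | intermediate
14 | (3S,7R,10R)-3,12-bis(tert-butyldimethylsilyloxy)eudesma-4,11(13)-dien-8-one | C=C(CO[Si](C)(C)C(C)(C)C)[C@H]1CC2=C(C)[C@@H](O[Si](C)(C)C(C)(C)C)CC[C@]2(C)CC1=O | intermediate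
15 | (3S,7R,8R,10R)-3,12-bis(tert-butyldimethylsilyloxy)eudesma-4,11(13)-dien-8-ol | C=C(CO[Si](C)(C)C(C)(C)C)[C@H]1CC2=C(C)[C@@H](O[Si](C)(C)C(C)(C)C)CC[C@]2(C)C[C@H]1O | intermediate
16 | (3S,7R,8R,10R)-8-acetoxy-3,12-bis(tert-butyldimethylsilyloxy)eudesma-4,11(13)-diene | C=C(CO[Si](C)(C)C(C)(C)C)[C@H]1CC2=C(C)[C@@H](O[Si](C)(C)C(C)(C)C)CC[C@]2(C)C[C@H]1OC(C)=O | intermediate
17 | (3S,7R,8R,10R)-8-acetoxyeudesma-4,11(13)-diene-3,12-diol | C=C(CO)[C@H]1CC2=C(C)[C@@H](O)CC[C@]2(C)C[C@H]1OC(C)=O | intermediate
18 | (3S,7R,8R,10R)-8-acetoxy-3-hydroxyeudesma-4,11(13)-dien-12-al | C=C(C=O)[C@H]1CC2=C(C)[C@@H](O)CC[C@]2(C)C[C@H]1OC(C)=O | intermediate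
19 | (3S,7R,8R,10R)-8-acetoxy-3-hydroxyeudesma-4,11(13)-dien-12-oic acid | C=C(C(=O)O)[C@H]1CC2=C(C)[C@@H](O)CC[C@]2(C)C[C@H]1OC(C)=O | intermediate
20 | methyl (3S,7R,8R,10R)-8-acetoxy-3-hydroxyeudesma-4,11(13)-dien-12-oate | C=C(C(=O)OC)[C@H]1CC2=C(C)[C@@H](O)CC[C@]2(C)C[C@H]1OC(C)=O | intermediate
21 | (2E)-3-methylpent-2-enoic acid | CC/C(C)=C/C(=O)O | starting material
22 | methyl (3S,7R,8R,10R)-8-acetoxy-3-[(2E)-3-methylpent-2-enoyloxy]eudesma-4,11(13)-dien-12-oate (CNP0118541.1) | C=C(C(=O)OC)[C@H]1CC2=C(C)[C@@H](OC(=O)/C=C(\C)CC)CC[C@]2(C)C[C@H]1OC(C)=O | target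

## Step count and least certain steps

Total: 17 steps. Longest linear sequence: 17 steps (1 → 22); compounds 2, 4 and 21 enter without steps of their own.

**Step 4 (key step).** Two processes may spoil it. The first is intermolecular conjugate addition of the extended enolate to the vinyl ketone of a second molecule. The second is weak facial discrimination at C10, because an axial C7 substituent flanked by two sp2 carbons costs little. Fallback, setting out from 6 and returning at 7: soft enolisation with TBSOTf and Et3N would give the cross-conjugated silyl trienol ether (5S)-3-[(2E)-3-(tert-butyldimethylsilyloxy)penta-2,4-dien-2-yl]-2-methyl-5-(prop-1-en-2-yl)cyclohex-2-en-1-one F4, needed with the vinyl group cis to the ring carbon. Heating in toluene should bring about a disrotatory 6π-electrocyclisation to the silyl dienol ether (7S,10S)-3-(tert-butyldimethylsilyloxy)eudesma-2,4,11-trien-9-one F5, and dilute aqueous acid would hydrolyse it to 7. This path is neutral and unimolecular, so no free enolate is present to attack a vinyl ketone, and C10 is set under kinetic instead of thermodynamic control.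

**Step 1.** Conjugate (1,4) addition of the amide enolate, or retro-aldol cleavage of the lithium aldolate before the quench, may erode the 1,2-adduct. Fallback, setting out from 1 and returning at 3: the lithium enolate of ethyl propanoate (LiN(i-Pr)2, THF, −78 °C), for which 1,2-addition to cyclohexenones is the kinetic rule, would give the β-hydroxy ester ethyl 2-[(5R)-1-hydroxy-2-methyl-5-(prop-1-en-2-yl)cyclohex-2-en-1-yl]propanoate F1. Aminolysis with MeNH(OMe)·HCl and i-PrMgCl would then convert it into 3.

**Step 3.** The tertiary β-hydroxy ketone may undergo retro-aldol cleavage or dehydration under the acidic chromium reagent, and the vinyl ketone may polymerise. Fallback, setting out from 3 and returning at 6: a 1,3-hydroxyl shift catalysed by Ph3SiOReO3 (heptavalent rhenium) would turn the aldol-type tertiary alcohol into the secondary allylic alcohol 2-[(5S)-3-hydroxy-2-methyl-5-(prop-1-en-2-yl)cyclohex-1-en-1-yl]-N-methoxy-N-methylpropanamide F2. The shift is driven by the tetrasubstituted alkene and F2 can no longer fragment. CH2=CHMgBr would then give 4-[(5S)-3-hydroxy-2-methyl-5-(prop-1-en-2-yl)cyclohex-1-en-1-yl]pent-1-en-3-one F3, and Dess–Martin periodinane would oxidise the ring carbinol to 6 under neutral conditions.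

**Step 6.** Loss of chemoselectivity, with hydride also reaching the C9 ketone, is the likely failure, since that ketone is only sterically protected. Fallback, setting out from 8 and returning at 10: exhaustive reduction with excess NaBH4 and CeCl3 would give the triol (3S,7S,10S)-eudesma-4,11(13)-diene-3,9,12-triol F6. Silylation of the primary and the allylic hydroxyl, with the C9 hydroxyl beside the quaternary carbon reacting last, would give (3S,7S,10S)-3,12-bis(tert-butyldimethylsilyloxy)eudesma-4,11(13)-dien-9-ol F7. Dess–Martin oxidation would restore the C9 ketone of 10.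

**Step 9.** Three failures are possible: incomplete metalation of the hindered hydrazone at C8, protonation instead of sulfenylation, or scrambling at the doubly allylic C7–H by excess alkyllithium. Fallback, setting out from 10 and returning at 14 (it replaces steps 8–10):
- Sulfenylation of the ketone enolate (LiN(i-Pr)2, then PhSSO2Ph) would give (3S,7R,10S)-3,12-bis(tert-butyldimethylsilyloxy)-8-(phenylsulfanyl)eudesma-4,11(13)-dien-9-one F8.
- NaBH4 would give the β-hydroxy sulfide (3S,7R,10S)-3,12-bis(tert-butyldimethylsilyloxy)-8-(phenylsulfanyl)eudesma-4,11(13)-dien-9-ol F9.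
- Syn-dehydration with the Burgess reagent, which needs no anti-periplanar hydrogen, would give the vinyl sulfide (3S,7R,10R)-3,12-bis(tert-butyldimethylsilyloxy)-8-(phenylsulfanyl)eudesma-4,8,11(13)-triene F10.
- Hydrolysis with HgCl2 and CaCO3 as in step 10 would deliver 14.

## Further compounds

F1 | step 1 | ethyl 2-[(5R)-1-hydroxy-2-methyl-5-(prop-1-en-2-yl)cyclohex-2-en-1-yl]propanoate (diastereomer mixture) | CC1=CC[C@H](CC1(O)C(C)C(=O)OCC)C(C)=C
F2 | step 3 | 2-[(5S)-3-hydroxy-2-methyl-5-(prop-1-en-2-yl)cyclohex-1-en-1-yl]-N-methoxy-N-methylpropanamide (diastereomer mixture) | CON(C)C(=O)C(C)C1=C(C)C(O)C[C@H](C1)C(C)=C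
F3 | step 3 | 4-[(5S)-3-hydroxy-2-methyl-5-(prop-1-en-2-yl)cyclohex-1-en-1-yl]pent-1-en-3-one (diastereomer mixture) | C=CC(=O)C(C)C1=C(C)C(O)C[C@H](C1)C(C)=C
F4 | step 4 | (5S)-3-[(2E)-3-(tert-butyldimethylsilyloxy)penta-2,4-dien-2-yl]-2-methyl-5-(prop-1-en-2-yl)cyclohex-2-en-1-one | C=C/C(O[Si](C)(C)C(C)(C)C)=C(/C)C1=C(C)C(=O)C[C@H](C1)C(C)=C
F5 | step 4 | (7S,10S)-3-(tert-butyldimethylsilyloxy)eudesma-2,4,11-trien-9-one | C=C(C)[C@H]1CC2=C(C)C(O[Si](C)(C)C(C)(C)C)=CC[C@]2(C)C(=O)C1
F6 | step 6 | (3S,7S,10S)-eudesma-4,11(13)-diene-3,9,12-triol (C9 epimers) | C=C(CO)[C@H]1CC2=C(C)[C@@H](O)CC[C@]2(C)C(O)C1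
F7 | step 6 | (3S,7S,10S)-3,12-bis(tert-butyldimethylsilyloxy)eudesma-4,11(13)-dien-9-ol (C9 epimers) | C=C(CO[Si](C)(C)C(C)(C)C)[C@H]1CC2=C(C)[C@@H](O[Si](C)(C)C(C)(C)C)CC[C@]2(C)C(O)C1
F8 | step 9 | (3S,7R,10S)-3,12-bis(tert-butyldimethylsilyloxy)-8-(phenylsulfanyl)eudesma-4,11(13)-dien-9-one (C8 epimers) | C=C(CO[Si](C)(C)C(C)(C)C)[C@H]1CC2=C(C)[C@@H](O[Si](C)(C)C(C)(C)C)CC[C@]2(C)C(=O)C1Sc3ccccc3
F9 | step 9 | (3S,7R,10S)-3,12-bis(tert-butyldimethylsilyloxy)-8-(phenylsulfanyl)eudesma-4,11(13)-dien-9-ol (C8 and C9 epimers) | C=C(CO[Si](C)(C)C(C)(C)C)[C@H]1CC2=C(C)[C@@H](O[Si](C)(C)C(C)(C)C)CC[C@]2(C)C(O)C1Sc3ccccc3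
F10 | step 9 | (3S,7R,10R)-3,12-bis(tert-butyldimethylsilyloxy)-8-(phenylsulfanyl)eudesma-4,8,11(13)-triene | C=C(CO[Si](C)(C)C(C)(C)C)[C@H]1CC2=C(C)[C@@H](O[Si](C)(C)C(C)(C)C)CC[C@]2(C)C=C1Sc3ccccc3
A1 | alternative 1 | tert-butyl 2-[(3S,7R,10S)-3-(tert-butyldimethylsilyloxy)-8-oxo-11,12,13-trinoreudesma-1,4-dien-7-yl]acetate | CC(C)(C)OC(=O)C[C@H]1CC2=C(C)[C@@H](O[Si](C)(C)C(C)(C)C)C=C[C@]2(C)CC1=O
A2 | alternative 2 | methyl 2-[(4aR,8aS)-6-(tert-butyldimethylsilyloxy)-2-methoxy-4a-methyl-1,4-dioxo-1,4,4a,5,8,8a-hexahydronaphthalen-7-yl]acetate (cis-fused) | COC1=CC(=O)[C@]2(C)CC(O[Si](C)(C)C(C)(C)C)=C(CC(=O)OC)C[C@@H]2C1=O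
A3 | alternative 3 | (3S,10R)-3-(tert-butyldimethylsilyloxy)-11,12,13-trinoreudesm-4-en-8-one ethylene ketal | C1CC2=C(C)[C@@H](O[Si](C)(C)C(C)(C)C)CC[C@]2(C)CC13OCCO3
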